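- You have a closed, stirred, isothermal vessel, and you are asked about the share of target at the end of 6.0 h.

| setting | teal | grey | zeta | delta | theta | beta |
|---|---|---|---|---|---|---|
| starting material | 0.050 M | 0.050 M | 0.050 M | 0.10 M | 0.20 M | 0.40 M |
| reagent | 0.14 M | 0.19 M | 0.0950 M | 0.0950 M | 0.0950 M | 0.0950 M |
| remark | run made earlier | run made earlier |  |  |  |  |
| time |  |  | 6.0 h | 6.0 h | 6.0 h | 6.0 h |

| run | time / h | target / % | over-reaction product / % |
|---|---|---|---|
| teal | 0.250 | 0.6 | 0 |
| teal | 0.667 | 1.8 | 0 |
| teal | 1.50 | 6.4 | 1.1 |
| teal | 4.00 | 18.3 | 12.3 |
| grey | 0.417 | 0.9 | 0.3 |
| grey | 1.33 | 6.3 | 0.3 |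
| grey | 2.50 | 14.0 | 4.8 |
| grey | 4.00 | 21.0 | 14.7 |

(scatter of a reading: 0.5 percentage points)

- the numbers in the tables scatter by 0.5 percentage points (one standard deviation)
- "hardly changes" means that all values lie within two and a half points (for a concentration: within two and a half percent of the largest)

1. share of target in all that became target or over-reaction product for zeta, delta, theta, beta, in this order
2. how that number moves from the first to the last of them (falls, then rises / rises, then falls / hardly changes / rises all the way / falls all the way)

- In teal and grey, over-reaction product grows in step with the target present. Its gain per hour over the mean target, between the last two readings, is 0.363 h⁻¹ in teal and 0.377 h⁻¹ in grey, so at these two charges of reagent the rate follows [target]. Take the mean as the ageing constant, the first-order rate at which target turns into over-reaction product: 0.370 h⁻¹.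
- Extrapolating teal's total of target and over-reaction product back to zero gives a lag of 0.688 h.
- Let a be the ageing constant times the time after the lag. With a steady supply of target, the share is one minus e to the minus a, divided by a. At 4.00 h this gives 57.6%, and grey reads 58.8%.
- At 6.0 h, a is 1.97, so your reckoning commits to 43.8% for zeta.
- The weak link is the steady supply in beta. Counting one reagent per target, an untested assumption, reagent is the limiting reagent there and caps the total at 23.8%. Teal's gain in that total between its last two readings, kept up from the lag to 6.0 h, comes to 49.1%, twice that cap.
- So let beta's supply start at teal's pace and taper evenly to zero at 6.0 h. That delivers 24.6%, against the cap of 23.8%, and the same integral gives a share of 30.3%.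
- The forecast gave 44%, 43%, 41% and 38%, and its shape was falls all the way: “The share falls slowly all the way”. It matches your zeta, but its beta stands above your 30.3%.
- The flasks give 46.0%, 45.0%, 42.6% and 36.6%, so the share falls all the way.

    starting material → intermediate (k = 0.180 h⁻¹)
    reagent + intermediate → target (k = 3.70 L mol⁻¹ h⁻¹)
    target → over-reaction product (k = 0.350 h⁻¹)

- In zeta, starting material fell to 34.0% by 6.00 h while target aged. Between 3.00 h and 6.00 h, the ageing constant on the mean target gives 17 percentage points of over-reaction product, against 17 points in the flask. In beta over the same hours, the constant gives 9.1 points against 9.4 points, while reagent fell to 8.98% of its charge by 6.00 h, when intermediate stood at 44.4%.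

(The data are simulated on assumed constants.)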